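## Structural features

The target is a B-type flavan-3-ol dimer: an epigallocatechin unit (chroman rings A and C, pyrogallol ring B on C2, a galloyl ester G on O3) is bonded through C4 to C8 of a (+)-catechin unit (chroman rings D and F, catechol ring E, free hydroxyl on C3 of ring F). Ring C holds three contiguous stereocentres, C2 (R), C3 (R) and C4 (R), with the ring-B aryl and the acyloxy group cis and the ring-D aryl on C4 trans to both; ring F keeps the 2R,3S (trans) pattern of natural catechin, which makes five stereocentres in all. C4 is a diarylmethine wedged between two 2,4,6-trioxygenated benzene rings, so the C4–C8 bond is crowded and ionises under acid, because both rings stabilise a C4 cation. Further fragile points are the gallate ester (base, acyl migration), the twelve free phenols (air oxidation, above all the two pyrogallol rings) and C2 of either unit, which epimerises in base once its para phenol is free. The real difficulty is to join C4 to C8 and not to C6 of ring D, with the C4 substituent trans to O3 in a 2,3-cis ring. The key step exploits ring A: C8a carries O1, the neighbouring C4a carries C4, and C5 next to C4a carries oxygen, which is the pattern left when an oxygen nucleophile and then a carbon electrophile add across a 3-alkoxybenzyne, so O1–C8a and C4a–C4 can be made in one operation from a 3,5-dioxygenated benzyne and an open-chain aldol that already holds C2, C3, ring B and ring D.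

## Logic of the disconnections

30 from 29. The thirteen benzylic O–C bonds on the twelve phenols and the ring-F hydroxyl are cut first. The free polyphenol is oxidised by air and epimerised by base, so it should appear only in the last step and under neutral conditions. The gain is that every earlier intermediate is a stable ether that can be chromatographed. The forward hydrogenolysis must spare the ester, the C4–C8 bond and both benzylic C2–O1 bonds.

29 from 27 and 28. The ester C–O bond at O3 is cut. An aroyl group would not survive aryllithium, fluoride or Lewis acid and could migrate, so it is put on late, onto the only free hydroxyl. 28 is purchasable and 27 is a mono-alcohol. The forward acylation must overcome an axial hydroxyl flanked by two aryl-bearing carbons.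

27 from 25 through 26. The C4–H bond is cut and its hydrogen is placed on silicon attached to O3, with C4 becoming a carbinol carbon. C4 is the one centre that ring formation leaves open, and a free hydride donor would be expected to approach the C4 cation anti to O3, which gives the 3,4-cis epimer; a hydride tied to O3 can only arrive on the O3 face. The gain is that the C4 configuration of 25 is irrelevant, since both epimers ionise to one cation. The forward step needs internal hydride transfer to outrun external reduction, proton loss from C3 and cleavage of the Si–O bond.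

25 from 24, and 24 from 22 through 23. The O3–Si bond and, one stage earlier, the O3–C(allyl) bond are the bonds involved. During ring construction O3 needs a mask that cannot wander to a neighbouring alkoxide and ignores fluoride; this excludes a silyl ether and points to an allyl ether. The mask must later leave without acid, because the C4 carbinol ionises easily. The gain is that 22 is the direct annulation product. The forward steps need a neutral deallylation and a silylation that tells the secondary from the tertiary hydroxyl.

22 from 15 and 20 through 21. O1–C8a and C4a–C4 are cut together, which opens ring C. Ring A leaves as an aryne equivalent, and what remains is an aldol chain whose carbinol oxygen is O1 and whose ketone carbon is C4. The cut is made here for three reasons: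
- ring A has the O/C/O pattern of a 3-alkoxyaryne adduct;
- C2 and C3 become acyclic aldol centres that are easy to control;
- ring D is attached to C4 through a ketone, so the C6/C8 choice of a Friedel–Crafts coupling never arises.

The gain is one ring and two bonds in a convergent union of a small achiral arene with a chain that carries four of the five stereocentres. The demands are that oxygen adds before carbon, at the aryne carbon remote from the flanking ether, and that the aldolate neither fragments by retro-aldol nor is quenched by a proton. For this reason the carbinol is stored in 15 as a fluoride-labile silyl ether, so that one reagent liberates 21 and the aryne together.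

20 from 17 through 18 and 19, and 17 from 16. The C–Si and O–S bonds, then the C–Br bond, are cut. Bromine marks the carbon between the hydroxyl and one ether; the silyl group reaches that carbon by O-to-C migration and the freed oxygen is sulfonylated. The gain is a symmetrical, purchasable phenol. The demand is bromination ortho and not para to the hydroxyl.

15 from 13 and 4 through 14. The C8–C(=O) bond is cut. An aryl anion plus an N-methoxy-N-methylamide fixes the attachment at C8 by the position of a halogen and stops at the ketone. The gain is two fragments of similar size, one holding the ring-F stereocentres and the other those of the future ring C. The demand is that a di-ortho-alkoxy aryllithium acylates a hindered amide without touching the α-centre, which is why the carbinol oxygen of 13 is silylated.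

4 from 3, 3 from 2, 2 from 1. The C8–Br bond and then five benzylic O–C bonds are cut. The lower unit with both its stereocentres comes from the chiral pool. The demands are bromination at C8 and not C6, and benzylation without C2 epimerisation.

13 from 12, 12 from 11, 11 from 8 and 9 through 10. The O–Si bond, the amide C–N bond (exchange of auxiliary for the methoxy(methyl)amino group) and then the chain C2–C3 bond (future C3–C2 of ring C) are cut, the last as an aldol. The stereocentres of ring F are too far away to bias an aldol of a ring-D ketone, so absolute configuration is taken from an auxiliary on the glycolate and ring D is attached afterwards. The gain is both centres in one step from purchasable 9. The demand is syn selectivity and auxiliary control of the enolate face.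

8 from 5 and 6 through 7. The N–acyl bond is cut, giving a purchasable acid and a purchasable auxiliary. The demand is clean N-acylation.

## Other disconnections considered

Alternative 1: The cut lies in the lower unit, at C4'–C3' and O1'–C2' of ring F (primes for the lower unit), so ring F is built last on a ring D already bonded to C4 of the complete, galloylated upper unit. In the forward direction the o-quinone methide A2 (exocyclic methylene on C4a', carbonyl at C8a') would be released from an ortho-hydroxybenzyl precursor and trapped by the (E)-enol carbonate A3 in an inverse-demand hetero-Diels–Alder reaction. Suprafacial addition would turn the E geometry into the 2,3-trans relation of A1.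
- In its favour: the reaction class (o-quinone methide plus electron-rich alkene) is well known, so its key step carries less mechanistic risk than the aryne annulation; on this point it is the better plan. A1 is one hydrogenolysis from 30, because the benzyl carbonate falls with the benzyl ethers; this is shorter than the five steps that follow 22, so it is also better on the endgame. C4 would have been set earlier by a conventional cation–arene coupling.
- Against it here: it builds the catechin half, the cheapest chiral-pool component, from scratch. C2' and C3' are remote from the stereocentres of ring C, so no substrate control of the diene face is to be expected, and the unwanted trans diastereomer would have to be removed unless a chiral catalyst is found. The alkene carries two donors (carbonate oxygen and dialkoxyaryl); only styrene-type polarisation gives the 2-aryl-3-oxy chroman, and enol-ether-type polarisation would give the 2-oxy-3-aryl isomer. The precursor of A2 needs a one-carbon unit placed ortho to the ring-D phenol on a molecule that already holds the acid-labile C4–C8 bond and the ester.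
- Comparison: on structure, the chosen plan takes four stereocentres from an auxiliary aldol and the chiral pool and the fifth from a tether, while this alternative leaves two uncontrolled. On mechanism it rests on better precedent. On step economy it is better after the key step and probably longer before it.

Alternative 2: The cut is again at C4–C4a and O1–C2 of ring C, but C2 is at the aldehyde oxidation level and carries neither ring B nor a C3 oxygen. In the forward direction a chiral secondary amine would convert enal A5 into an iminium ion, phenol 16 would add through its ortho carbon to the β-carbon, and the phenol oxygen would close onto the aldehyde to give lactol A4 with C4 set.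
- In its favour: this is the only one of the four plans that sets C4 directly, catalytically and under reagent control; this is better than the chosen plan, which needs a separate, unprecedented hydride delivery for that centre. The reaction type is established for electron-rich phenols and β-aryl enals, so its key step is also the safer one. Both partners are simple, and 16 is a compound of the chosen route as well.
- Against it here: the β-aryl group of A5 is flanked by two ortho oxygens and is strongly donating, so the iminium ion is hindered and weakly electrophilic. A4 contains none of ring B, the C3 oxygen or the ester. C2 and C3 would have to be built afterwards as two further stereocentres in the cis relation (for example through the lactone, α-oxygenation, aryl addition and reduction of the hemiketal), roughly six more operations, each with its own selectivity question.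
- Comparison: structurally it solves the hardest centre first and the easier ones late, whereas 15 brings C2, C3 and ring B from one aldol. Mechanistically its key step is safer. In step count and stereochemical bookkeeping after the key step it is clearly weaker.

Alternative 3: The cut is at C3–C4 and O1–C2. In the forward direction the diarylcarbinol A7 would lose water to the ring-A o-quinone methide, the enol or enolate of ketone A8 would add to its exocyclic carbon (the future C4), and the phenol oxygen would then add to the ketone to give hemiketal A6. Reduction at C2, desilylation, galloylation and hydrogenolysis would follow.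
- In its favour: it is convergent from simple pieces. Forming C3–C4 sets C3 and C4 in one step, so no separate operation on C4 is needed; on this point it is better than the chosen plan. The number of steps after the key step is about equal to that after 22. Conjugate additions of enolates to o-quinone methides are known, so it is closer to precedent.
- Against it here: C3 and C4 must be formed trans and in the right absolute sense in one intermolecular step, for which the only resident stereocentres (ring F) are remote. A chiral catalyst would therefore have to control a quinone methide that is strongly donor-stabilised and hindered (its exocyclic carbon bears the di-ortho-substituted ring D), that is, a poor electrophile. The α-silyloxy enolate of A8 is prone to silyl migration. C2 is left for a hemiketal reduction that must deliver hydrogen trans to O3.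
- Comparison: structurally both plans close ring C with ring D already on C4. The chosen plan fixes C2 and C3 securely and leaves C4; this alternative fixes C4 together with C3 under weak control and leaves C2. Mechanistically it is closer to precedent. Step economy is about equal.

Key step: step 11

Remark on the chemistry: 2-(allyloxy)acetic acid 5 and 3,5-bis(benzyloxy)phenol 16 are taken as purchasable building blocks.

## Route

Step 1
Reactants: 1 (+)-catechin
Product: 2 5,7,3',4'-tetra-O-benzyl-(+)-catechin
Conditions: BnBr, K2CO3, DMF, 0 °C → rt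
Reagents that add atoms: benzyl bromide, BrCc1ccccc1
Why: Williamson etherification of the four phenols; the carbonate base leaves the secondary C3 hydroxyl alone and, used cold under argon, limits base-induced C2 epimerisation.

Step 2
Reactants: 2 5,7,3',4'-tetra-O-benzyl-(+)-catechin
Product: 3 3,5,7,3',4'-penta-O-benzyl-(+)-catechin
Conditions: NaH, BnBr, DMF, 0 °C → rt
Reagents that add atoms: benzyl bromide, BrCc1ccccc1
Why: Williamson etherification of the remaining secondary alcohol; with every phenol capped, no quinone methide path to C2 epimerisation is open.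

Step 3
Reactants: 3 3,5,7,3',4'-penta-O-benzyl-(+)-catechin
Product: 4 8-bromo-3,5,7,3',4'-penta-O-benzyl-(+)-catechin
Conditions: NBS, CH2Cl2, −78 → 0 °C
Reagents that add atoms: N-bromosuccinimide, O=C1CCC(=O)N1Br
Why: Electrophilic aromatic bromination; C8 is the more reactive of the two free ring-D positions in 5,7-dialkoxyflavans, so one equivalent should brominate there.

Step 4
Reactants: 5 2-(allyloxy)acetic acid; 6 (S)-4-benzyl-1,3-oxazolidin-2-one
Product: 8 (S)-3-[2-(allyloxy)acetyl]-4-benzyl-1,3-oxazolidin-2-one, via mixed pivalic anhydride 7 (not isolated)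
Conditions: PivCl, Et3N, THF, −20 °C; then 6, LiCl, −20 °C → rt
Reagents that add atoms: none
Why: N-acylation of the oxazolidinone through a mixed anhydride; the hindered pivaloyl carbonyl directs attack to the glycolyl carbonyl.

Step 5
Reactants: 8 (S)-3-[2-(allyloxy)acetyl]-4-benzyl-1,3-oxazolidin-2-one; 9 3,4,5-tris(benzyloxy)benzaldehyde
Product: 11 (S)-3-[(2S,3R)-2-(allyloxy)-3-hydroxy-3-[3,4,5-tris(benzyloxy)phenyl]propanoyl]-4-benzyl-1,3-oxazolidin-2-one, via dibutylboron (Z)-enolate 10 (not isolated)
Conditions: Bu2BOTf, i-Pr2NEt, CH2Cl2, −78 → 0 °C; then 9, −78 → 0 °C; H2O2, MeOH, pH 7 buffer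
Reagents that add atoms: none
Why: Evans syn aldol reaction of a glycolate imide; the (Z)-boron enolate reacts through a closed chair transition state on the enolate face away from the benzyl group of the dipole-minimised auxiliary, which sets both new centres (2S,3R, syn), the future C3 and C2 of ring C.

Step 6
Reactants: 11 (S)-3-[(2S,3R)-2-(allyloxy)-3-hydroxy-3-[3,4,5-tris(benzyloxy)phenyl]propanoyl]-4-benzyl-1,3-oxazolidin-2-one
Product: 12 (2S,3R)-2-(allyloxy)-3-hydroxy-N-methoxy-N-methyl-3-[3,4,5-tris(benzyloxy)phenyl]propanamide
Conditions: MeNHOMe·HCl, AlMe3, CH2Cl2, −20 → 0 °C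
Reagents that add atoms: N,O-dimethylhydroxylamine hydrochloride, CNOC.Cl
Why: Aluminium amide transamination of the imide to the Weinreb amide; the free β-hydroxyl binds aluminium and directs attack to the exocyclic carbonyl, and no base able to cause retro-aldol or α-epimerisation is present.

Step 7
Reactants: 12 (2S,3R)-2-(allyloxy)-3-hydroxy-N-methoxy-N-methyl-3-[3,4,5-tris(benzyloxy)phenyl]propanamide
Product: 13 (2S,3R)-2-(allyloxy)-N-methoxy-N-methyl-3-(triethylsilyloxy)-3-[3,4,5-tris(benzyloxy)phenyl]propanamide
Conditions: TESCl, imidazole, DMF, 0 °C → rt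
Reagents that add atoms: chlorotriethylsilane, CC[Si](Cl)(CC)CC
Why: Silylation of the secondary benzylic alcohol; the triethylsilyl ether shields the carbinol from the aryllithium of step 8 and later serves as the fluoride-labile mask of the alkoxide in step 11.

Step 8
Reactants: 4 8-bromo-3,5,7,3',4'-penta-O-benzyl-(+)-catechin; 13 (2S,3R)-2-(allyloxy)-N-methoxy-N-methyl-3-(triethylsilyloxy)-3-[3,4,5-tris(benzyloxy)phenyl]propanamide
Product: 15 (2S,3R)-2-(allyloxy)-1-(penta-O-benzylcatechin-8-yl)-3-(triethylsilyloxy)-3-[3,4,5-tris(benzyloxy)phenyl]propan-1-one, via 8-lithio arene 14 (not isolated)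
Conditions: n-BuLi, THF, −78 °C; then 13, −78 → −20 °C; aq NH4Cl
Reagents that add atoms: none
Why: Bromine–lithium exchange followed by Weinreb ketone synthesis; the chelated tetrahedral adduct persists until the quench, so no enolisable ketone meets the aryllithium and the two chain stereocentres are untouched.

Step 9
Reactants: 16 3,5-bis(benzyloxy)phenol
Product: 17 2-bromo-3,5-bis(benzyloxy)phenol
Conditions: NBS, i-Pr2NH (cat.), CH2Cl2, −78 → 0 °C
Reagents that add atoms: N-bromosuccinimide, O=C1CCC(=O)N1Br
Why: Amine-catalysed ortho-selective bromination of a phenol; the N-bromoamine hydrogen-bonded to the hydroxyl delivers bromine to the adjacent carbon and not to the carbon between the two ethers.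

Step 10
Reactants: 17 2-bromo-3,5-bis(benzyloxy)phenol
Product: 20 3,5-bis(benzyloxy)-2-(trimethylsilyl)phenyl trifluoromethanesulfonate, via aryl trimethylsilyl ether 18 (not isolated), via lithium 2-silylphenoxide 19 (not isolated)
Conditions: HMDS, THF, reflux, then evaporation; n-BuLi, THF, −78 °C; then Tf2O, −78 °C → rt
Reagents that add atoms: hexamethyldisilazane, C[Si](C)(C)N[Si](C)(C)C; trifluoromethanesulfonic anhydride, O=S(=O)(OS(=O)(=O)C(F)(F)F)C(F)(F)F
Why: O-silylation, bromine–lithium exchange and retro-Brook (1,3 O-to-C) silyl shift place silicon on the carbon between two oxygens, and the phenoxide set free is triflated; this is the standard sequence to 2-silylaryl triflates.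

Step 11
Reactants: 15 (2S,3R)-2-(allyloxy)-1-(penta-O-benzylcatechin-8-yl)-3-(triethylsilyloxy)-3-[3,4,5-tris(benzyloxy)phenyl]propan-1-one; 20 3,5-bis(benzyloxy)-2-(trimethylsilyl)phenyl trifluoromethanesulfonate
Product: 22 (2R,3S)-3-(allyloxy)-5,7-bis(benzyloxy)-4-(penta-O-benzylcatechin-8-yl)-2-[3,4,5-tris(benzyloxy)phenyl]chroman-4-ol (2,3-cis; both C4 epimers), via cesium aldolate 21 (not isolated)
Conditions: CsF, 18-crown-6, THF, −20 → 0 °C (20 added over 2 h)
Reagents that add atoms: none
Why: Proposed new method: fluoride cleaves the O–SiEt3 bond of 15 to the cesium aldolate 21 and in the same medium converts 20 into 3,5-bis(benzyloxy)benzyne; the alkoxide adds to the aryne carbon remote from the flanking benzyloxy group (the future C8a), as the distortion of 3-alkoxyarynes dictates, which leaves the aryl anion on the future C4a where the adjacent C–O bond stabilises it. That anion adds to the ketone carbon in a 6-exo-trig closure that forms C4a–C4 and ring C as a 4-aryl-4-hydroxychroman. The closest known reaction type is the fluoride-induced annulation of arynes with salicylates and 2-hydroxyaryl ketones to xanthones and xanthenols (O-arylation, then anionic closure onto the carbonyl); what is new is an aliphatic aldolate in place of a phenoxide. The step needs oxygen at C8a and carbon at C4a, which the aryne polarisation and the six-membered tether secure, and it needs the aldol to survive, which is addressed by keeping the carbinol as a neutral silyl ether so that alkoxide appears only while aryne is being produced, under aprotic conditions and next to a non-migrating allyl ether. Alkoxide that meets no aryne is expected to attack the trimethylsilyl group of 20, which masks it again and releases one more aryne, so free aldolate should not accumulate. C2 and C3 are carried unchanged from the aldol (2,3-cis); the new carbinol centre C4 is not controlled and need not be, since both epimers give the same cation in step 14.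

Step 12
Reactants: 22 (2R,3S)-3-(allyloxy)-5,7-bis(benzyloxy)-4-(penta-O-benzylcatechin-8-yl)-2-[3,4,5-tris(benzyloxy)phenyl]chroman-4-ol
Product: 24 (2R,3S)-5,7-bis(benzyloxy)-4-(penta-O-benzylcatechin-8-yl)-2-[3,4,5-tris(benzyloxy)phenyl]chromane-3,4-diol (2,3-cis; both C4 epimers), via propenyl ether 23 (not isolated)
Conditions: [Ir(cod)(PMePh2)2]PF6 (cat., activated with H2), THF, rt; then OsO4 (cat.), NMO, THF/H2O, rt
Reagents that add atoms: none
Why: Iridium hydride-catalysed isomerisation of the allyl ether to the propenyl ether, then Upjohn dihydroxylation of the enol ether, whose hemiacetal collapses to the free alcohol; both stages are neutral, so the acid-labile diaryl carbinol and the benzyl ethers should be untouched.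

Step 13
Reactants: 24 (2R,3S)-5,7-bis(benzyloxy)-4-(penta-O-benzylcatechin-8-yl)-2-[3,4,5-tris(benzyloxy)phenyl]chromane-3,4-diol
Product: 25 (2R,3S)-5,7-bis(benzyloxy)-3-(diisopropylsilyloxy)-4-(penta-O-benzylcatechin-8-yl)-2-[3,4,5-tris(benzyloxy)phenyl]chroman-4-ol (both C4 epimers)
Conditions: i-Pr2SiHCl, imidazole, CH2Cl2, 0 °C
Reagents that add atoms: chlorodiisopropylsilane, CC(C)[SiH](Cl)C(C)C
Why: Silylation of the secondary C3 hydroxyl; the tertiary C4 hydroxyl, flanked by two ortho-disubstituted aryl groups, is too hindered to react, so the Si–H group sits on the oxygen next to C4.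

Step 14
Reactants: 25 (2R,3S)-5,7-bis(benzyloxy)-3-(diisopropylsilyloxy)-4-(penta-O-benzylcatechin-8-yl)-2-[3,4,5-tris(benzyloxy)phenyl]chroman-4-ol
Product: 27 (2R,3R,4R)-5,7-bis(benzyloxy)-4-(penta-O-benzylcatechin-8-yl)-2-[3,4,5-tris(benzyloxy)phenyl]chroman-3-ol (2,3-cis-3,4-trans), via fluorosilyl ether 26 (not isolated)
Conditions: BF3·OEt2, CH2Cl2 (0.005 M), −78 → −20 °C; then TBAF, THF, 0 °C
Reagents that add atoms: none
Why: Proposed new method: BF3 ionises the tertiary carbinol to the diaryl-stabilised C4 cation; in the 2,3-cis half-chair the axial C3–O bond runs parallel to the empty orbital, so the Si–H held on O3 can pass its hydride through a five-membered transition state only to the O3 face, which puts H4 cis to O3 and ring D trans (4R), and the silyl cation is caught as fluorosilyl ether 26, which fluoride cleaves in the same flask. The closest known reaction types are the Lewis acid-promoted intramolecular hydrosilylation of hydroxy ketones as their diisopropylsilyl ethers and the intramolecular ionic hydrogenation of hydroxy alkenes through hydridosilyl ethers. High dilution suppresses intermolecular transfer, and the equatorial C3–H lies near the nodal plane of the cation, which disfavours hydride shift and elimination.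

Step 15
Reactants: 27 (2R,3R,4R)-5,7-bis(benzyloxy)-4-(penta-O-benzylcatechin-8-yl)-2-[3,4,5-tris(benzyloxy)phenyl]chroman-3-ol; 28 3,4,5-tris(benzyloxy)benzoic acid
Product: 29 (2R,3R,4R)-5,7-bis(benzyloxy)-4-(penta-O-benzylcatechin-8-yl)-2-[3,4,5-tris(benzyloxy)phenyl]chroman-3-yl 3,4,5-tris(benzyloxy)benzoate
Conditions: DCC, DMAP, CH2Cl2, rt
Reagents that add atoms: none
Why: Steglich esterification of the only free hydroxyl; no stereocentre is involved, and the acylpyridinium intermediate should be reactive enough for the hindered axial alcohol.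

Step 16
Reactants: 29 (2R,3R,4R)-5,7-bis(benzyloxy)-4-(penta-O-benzylcatechin-8-yl)-2-[3,4,5-tris(benzyloxy)phenyl]chroman-3-yl 3,4,5-tris(benzyloxy)benzoate
Product: 30 epigallocatechin 3-O-gallate-(4β→8)-catechin (CNP0129434.1)
Conditions: H2 (1 atm), Pd(OH)2/C, THF/MeOH/H2O, rt
Reagents that add atoms: none
Why: Hydrogenolysis of all thirteen benzyl ethers under neutral conditions that should leave the gallate ester, the C4–C8 bond and the flavan C2–O1 bonds intact; filtration under argon and freeze-drying limit air oxidation of the product.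

## Compound list

1 | (+)-catechin, (2R,3S)-2-(3,4-dihydroxyphenyl)chromane-3,5,7-triol | Oc1cc(O)c2c(c1)O[C@H](c1ccc(O)c(O)c1)[C@@H](O)C2 | starting material
2 | 5,7,3',4'-tetra-O-benzyl-(+)-catechin (2R,3S) | c1c(OCc9ccccc9)cc(OCc9ccccc9)c2c1O[C@H](c1ccc(OCc9ccccc9)c(OCc9ccccc9)c1)[C@@H](O)C2 | intermediate
3 | 3,5,7,3',4'-penta-O-benzyl-(+)-catechin (2R,3S) | c1c(OCc9ccccc9)cc(OCc9ccccc9)c2c1O[C@H](c1ccc(OCc9ccccc9)c(OCc9ccccc9)c1)[C@@H](OCc9ccccc9)C2 | intermediate
4 | 8-bromo-3,5,7,3',4'-penta-O-benzyl-(+)-catechin (2R,3S) | Brc1c(OCc9ccccc9)cc(OCc9ccccc9)c2c1O[C@H](c1ccc(OCc9ccccc9)c(OCc9ccccc9)c1)[C@@H](OCc9ccccc9)C2 | intermediate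
5 | 2-(allyloxy)acetic acid | C=CCOCC(=O)O | starting material
6 | (S)-4-benzyl-1,3-oxazolidin-2-one | O=C1N[C@@H](Cc2ccccc2)CO1 | starting material
7 | 2-(allyloxy)acetic pivalic anhydride (formed in the flask) | C=CCOCC(=O)OC(=O)C(C)(C)C | intermediate
8 | (S)-3-[2-(allyloxy)acetyl]-4-benzyl-1,3-oxazolidin-2-one | C=CCOCC(=O)N1[C@@H](Cc2ccccc2)COC1=O | intermediate
9 | 3,4,5-tris(benzyloxy)benzaldehyde | O=Cc1cc(OCc2ccccc2)c(OCc2ccccc2)c(OCc2ccccc2)c1 | starting material
10 | dibutylboron (Z)-enolate of 8 (formed in the flask) | C=CCO/C=C(\OB(CCCC)CCCC)N1[C@@H](Cc2ccccc2)COC1=O | intermediate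
11 | (S)-3-[(2S,3R)-2-(allyloxy)-3-hydroxy-3-[3,4,5-tris(benzyloxy)phenyl]propanoyl]-4-benzyl-1,3-oxazolidin-2-one (syn aldol) | O[C@H](c5cc(OCc9ccccc9)c(OCc9ccccc9)c(OCc9ccccc9)c5)[C@H](OCC=C)C(=O)N1[C@@H](Cc2ccccc2)COC1=O | intermediate
12 | (2S,3R)-2-(allyloxy)-3-hydroxy-N-methoxy-N-methyl-3-[3,4,5-tris(benzyloxy)phenyl]propanamide | O[C@H](c5cc(OCc9ccccc9)c(OCc9ccccc9)c(OCc9ccccc9)c5)[C@H](OCC=C)C(=O)N(C)OC | intermediate
13 | (2S,3R)-2-(allyloxy)-N-methoxy-N-methyl-3-(triethylsilyloxy)-3-[3,4,5-tris(benzyloxy)phenyl]propanamide | CC[Si](CC)(CC)O[C@H](c5cc(OCc9ccccc9)c(OCc9ccccc9)c(OCc9ccccc9)c5)[C@H](OCC=C)C(=O)N(C)OC | intermediate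
14 | 8-lithio-3,5,7,3',4'-penta-O-benzyl-(+)-catechin (formed in the flask) | [Li]c1c(OCc9ccccc9)cc(OCc9ccccc9)c2c1O[C@H](c1ccc(OCc9ccccc9)c(OCc9ccccc9)c1)[C@@H](OCc9ccccc9)C2 | intermediate
15 | (2S,3R)-2-(allyloxy)-1-(penta-O-benzylcatechin-8-yl)-3-(triethylsilyloxy)-3-[3,4,5-tris(benzyloxy)phenyl]propan-1-one (syn aldol as its O-triethylsilyl ether; key-step precursor) | CC[Si](CC)(CC)O[C@H](c5cc(OCc9ccccc9)c(OCc9ccccc9)c(OCc9ccccc9)c5)[C@H](OCC=C)C(=O)c2c(OCc9ccccc9)cc(OCc9ccccc9)c3c2O[C@H](c4ccc(OCc9ccccc9)c(OCc9ccccc9)c4)[C@@H](OCc9ccccc9)C3 | intermediate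
16 | 3,5-bis(benzyloxy)phenol | Oc1cc(OCc2ccccc2)cc(OCc2ccccc2)c1 | starting material
17 | 2-bromo-3,5-bis(benzyloxy)phenol | Oc1cc(OCc2ccccc2)cc(OCc2ccccc2)c1Br | intermediate
18 | [2-bromo-3,5-bis(benzyloxy)phenoxy]trimethylsilane (formed in the flask) | C[Si](C)(C)Oc1cc(OCc2ccccc2)cc(OCc2ccccc2)c1Br | intermediate
19 | lithium 3,5-bis(benzyloxy)-2-(trimethylsilyl)phenoxide (formed in the flask) | [Li+].[O-]c1cc(OCc2ccccc2)cc(OCc2ccccc2)c1[Si](C)(C)C | intermediate
20 | 3,5-bis(benzyloxy)-2-(trimethylsilyl)phenyl trifluoromethanesulfonate (key-step precursor) | C[Si](C)(C)c1c(OCc9ccccc9)cc(OCc9ccccc9)cc1OS(=O)(=O)C(F)(F)F | intermediate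
21 | cesium (1R,2S)-2-(allyloxy)-3-oxo-3-(penta-O-benzylcatechin-8-yl)-1-[3,4,5-tris(benzyloxy)phenyl]propan-1-olate (alkoxide of the syn aldol, formed in the flask) | [Cs+].[O-][C@H](c5cc(OCc9ccccc9)c(OCc9ccccc9)c(OCc9ccccc9)c5)[C@H](OCC=C)C(=O)c2c(OCc9ccccc9)cc(OCc9ccccc9)c3c2O[C@H](c4ccc(OCc9ccccc9)c(OCc9ccccc9)c4)[C@@H](OCc9ccccc9)C3 | intermediate
22 | (2R,3S)-3-(allyloxy)-5,7-bis(benzyloxy)-4-(penta-O-benzylcatechin-8-yl)-2-[3,4,5-tris(benzyloxy)phenyl]chroman-4-ol (2,3-cis, ring-B aryl and O3 on the same face; both C4 epimers; key-step product) | C=CCO[C@@H]1C(O)(c2c(OCc9ccccc9)cc(OCc9ccccc9)c3c2O[C@H](c4ccc(OCc9ccccc9)c(OCc9ccccc9)c4)[C@@H](OCc9ccccc9)C3)c7c(OCc9ccccc9)cc(OCc9ccccc9)cc7O[C@@H]1c5cc(OCc9ccccc9)c(OCc9ccccc9)c(OCc9ccccc9)c5 | intermediate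
23 | (E)-prop-1-enyl ether corresponding to 22 (formed in the flask) | C/C=C/O[C@@H]1C(O)(c2c(OCc9ccccc9)cc(OCc9ccccc9)c3c2O[C@H](c4ccc(OCc9ccccc9)c(OCc9ccccc9)c4)[C@@H](OCc9ccccc9)C3)c7c(OCc9ccccc9)cc(OCc9ccccc9)cc7O[C@@H]1c5cc(OCc9ccccc9)c(OCc9ccccc9)c(OCc9ccccc9)c5 | intermediate
24 | (2R,3S)-5,7-bis(benzyloxy)-4-(penta-O-benzylcatechin-8-yl)-2-[3,4,5-tris(benzyloxy)phenyl]chromane-3,4-diol (2,3-cis; both C4 epimers) | O[C@@H]1C(O)(c2c(OCc9ccccc9)cc(OCc9ccccc9)c3c2O[C@H](c4ccc(OCc9ccccc9)c(OCc9ccccc9)c4)[C@@H](OCc9ccccc9)C3)c7c(OCc9ccccc9)cc(OCc9ccccc9)cc7O[C@@H]1c5cc(OCc9ccccc9)c(OCc9ccccc9)c(OCc9ccccc9)c5 | intermediate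
25 | (2R,3S)-5,7-bis(benzyloxy)-3-(diisopropylsilyloxy)-4-(penta-O-benzylcatechin-8-yl)-2-[3,4,5-tris(benzyloxy)phenyl]chroman-4-ol (2,3-cis; both C4 epimers) | CC(C)[SiH](C(C)C)O[C@@H]1C(O)(c2c(OCc9ccccc9)cc(OCc9ccccc9)c3c2O[C@H](c4ccc(OCc9ccccc9)c(OCc9ccccc9)c4)[C@@H](OCc9ccccc9)C3)c7c(OCc9ccccc9)cc(OCc9ccccc9)cc7O[C@@H]1c5cc(OCc9ccccc9)c(OCc9ccccc9)c(OCc9ccccc9)c5 | intermediate
26 | (2R,3R,4R)-3-[fluoro(diisopropyl)silyloxy]-5,7-bis(benzyloxy)-4-(penta-O-benzylcatechin-8-yl)-2-[3,4,5-tris(benzyloxy)phenyl]chromane (formed in the flask) | CC(C)[Si](F)(C(C)C)O[C@@H]1[C@@H](c2c(OCc9ccccc9)cc(OCc9ccccc9)c3c2O[C@H](c4ccc(OCc9ccccc9)c(OCc9ccccc9)c4)[C@@H](OCc9ccccc9)C3)c7c(OCc9ccccc9)cc(OCc9ccccc9)cc7O[C@@H]1c5cc(OCc9ccccc9)c(OCc9ccccc9)c(OCc9ccccc9)c5 | intermediate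
27 | (2R,3R,4R)-5,7-bis(benzyloxy)-4-(penta-O-benzylcatechin-8-yl)-2-[3,4,5-tris(benzyloxy)phenyl]chroman-3-ol (2,3-cis-3,4-trans) | O[C@@H]1[C@@H](c2c(OCc9ccccc9)cc(OCc9ccccc9)c3c2O[C@H](c4ccc(OCc9ccccc9)c(OCc9ccccc9)c4)[C@@H](OCc9ccccc9)C3)c7c(OCc9ccccc9)cc(OCc9ccccc9)cc7O[C@@H]1c5cc(OCc9ccccc9)c(OCc9ccccc9)c(OCc9ccccc9)c5 | intermediate
28 | 3,4,5-tris(benzyloxy)benzoic acid | OC(=O)c1cc(OCc2ccccc2)c(OCc2ccccc2)c(OCc2ccccc2)c1 | starting material
29 | (2R,3R,4R)-5,7-bis(benzyloxy)-4-(penta-O-benzylcatechin-8-yl)-2-[3,4,5-tris(benzyloxy)phenyl]chroman-3-yl 3,4,5-tris(benzyloxy)benzoate (trideca-O-benzyl ether of 30) | O=C(c6cc(OCc9ccccc9)c(OCc9ccccc9)c(OCc9ccccc9)c6)O[C@@H]1[C@@H](c2c(OCc9ccccc9)cc(OCc9ccccc9)c3c2O[C@H](c4ccc(OCc9ccccc9)c(OCc9ccccc9)c4)[C@@H](OCc9ccccc9)C3)c7c(OCc9ccccc9)cc(OCc9ccccc9)cc7O[C@@H]1c5cc(OCc9ccccc9)c(OCc9ccccc9)c(OCc9ccccc9)c5 | intermediate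
30 | (2R,3R,4R)-4-[(2R,3S)-2-(3,4-dihydroxyphenyl)-3,5,7-trihydroxychroman-8-yl]-5,7-dihydroxy-2-(3,4,5-trihydroxyphenyl)chroman-3-yl 3,4,5-trihydroxybenzoate (CNP0129434.1) | O=C(O[C@@H]1[C@@H](c2c(O)cc(O)c3c2O[C@H](c2ccc(O)c(O)c2)[C@@H](O)C3)c2c(O)cc(O)cc2O[C@@H]1c1cc(O)c(O)c(O)c1)c1cc(O)c(O)c(O)c1 | target

## Step count and least certain steps

Total: 16 steps. Longest linear sequence: 11 steps (steps 4, 5, 6, 7, 8, 11, 12, 13, 14, 15 and 16).

Step 11 (key step, new method). The most likely failures are fragmentation of the liberated aldolate 21 by retro-aldol before it meets an aryne; quenching of the aryl anion by proton transfer (from C3–H within the molecule, followed by β-elimination of the new aryloxy group, or from traces of water) in place of carbonyl addition; and a mismatch between the rates of silyl ether cleavage and aryne release. The reasons are that free alkoxides of aldols from electron-rich aldehydes fragment easily and that the ketone is shielded by the two ortho oxygens of ring D. Fallback, by known chemistry: 22 is assembled by adding an aryllithium to a flavan-4-one. It sets out from 4 and from purchased (−)-epigallocatechin F1. The five phenols of F1 would be benzylated (BnBr, K2CO3, DMF) to the penta-O-benzyl ether F2, and O3 allylated (NaH, allyl bromide, DMF) to the 3-O-allyl ether F3. C4 would then be oxidised (DDQ, CH2Cl2/H2O) to the 4-hydroxy compound F4 and further (Dess–Martin oxidation) to the 3-allyloxyflavan-4-one F5. Aryllithium 14, made from 4 as in step 8, would be added to F5 in THF at −78 °C and should give 22, where the route is rejoined. This gives up the aryne construction of ring C and takes C2 and C3 from the chiral pool.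

Step 14 (new method). The most likely failures are erosion of facial selectivity by intermolecular hydride transfer or by a 1,5-hydride shift from the CH2 of a neighbouring benzyl ether; slow hydride transfer to a strongly stabilised cation, with loss of the C3 proton competing; and cleavage of the Si–O tether by BF3 before transfer. The reasons are that an alkoxysilane is a weak hydride donor and the five-membered transition state is strained. Fallback, by known chemistry: C4 is set by Lewis acid-mediated arylation of a flavan-4-yl cation, in which the arene enters anti to O3. It sets out from 3 and from F2 (made as in the fallback to step 11). F2 would be oxidised at C4 in the presence of 2-ethoxyethanol (DDQ, CH2Cl2) to the 4β-(2-ethoxyethoxy) ether F6, and O3 acetylated (Ac2O, DMAP, pyridine) to the acetate F7. F7 would be coupled with an excess of 3 (TMSOTf, CH2Cl2, −78 °C) to the 3-O-acetyl dimer F8, and methanolysis (K2CO3, MeOH/THF) should give 27, where the route is rejoined. Its own weak points are attack at C6 of 3 and further oligomerisation.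

Step 8. The most likely failure is slow acylation of the di-ortho-alkoxy aryllithium 14 by the hindered amide 13, so that proton transfer from the α-carbon of 13 (followed by β-elimination of silanolate) takes over and 14 ends as 3. Fallback: 13 is reduced to the aldehyde F9 (DIBAL-H, THF, −78 °C); 14 is added to this less hindered, more electrophilic carbonyl to give the secondary carbinol F10 (mixture at the new centre); Dess–Martin oxidation should then give 15. It sets out from 13 and returns at 15.

Step 9. The most likely failure is bromination para to the hydroxyl (between the two ether groups) or double bromination, because all three free ring positions are strongly activated. Fallback: directed ortho-metalation in place of halogenation. 16 would be converted into the N-isopropylcarbamate F11 (i-PrNCO, Et3N, CH2Cl2). F11 would be N-silylated, lithiated between the carbamate and an ether oxygen and quenched (TMSOTf, TMEDA; n-BuLi, −78 °C; TMSCl) to the 2-silyl carbamate F12. Carbamate cleavage and triflation in one flask (Et2NH, DBU, MeCN, 40 °C; then PhNTf2) should give 20. It sets out from 16 and returns at 20, bypassing 17 to 19.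

Step 12. The most likely failures are ionisation of the tertiary diaryl carbinol by traces of acid from the cationic iridium catalyst, and incomplete isomerisation that leaves allyl ether to be dihydroxylated and not cleaved. Fallback: single-electron reductive cleavage of the allyl ether with SmI2, i-PrNH2 and water in THF at rt, which should take 22 directly to 24 without a propenyl ether; it sets out from 22, returns at 24 and makes no new compound (F0).

## Further compounds

F1 | step 11 | (−)-epigallocatechin, (2R,3R)-2-(3,4,5-trihydroxyphenyl)chromane-3,5,7-triol | O[C@@H]1Cc2c(O)cc(O)cc2O[C@@H]1c1cc(O)c(O)c(O)c1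
F2 | step 11 | 5,7,3',4',5'-penta-O-benzyl-(−)-epigallocatechin | O[C@@H]1Cc7c(OCc9ccccc9)cc(OCc9ccccc9)cc7O[C@@H]1c5cc(OCc9ccccc9)c(OCc9ccccc9)c(OCc9ccccc9)c5
F3 | step 11 | 3-O-allyl-5,7,3',4',5'-penta-O-benzyl-(−)-epigallocatechin | C=CCO[C@@H]1Cc7c(OCc9ccccc9)cc(OCc9ccccc9)cc7O[C@@H]1c5cc(OCc9ccccc9)c(OCc9ccccc9)c(OCc9ccccc9)c5
F4 | step 11 | 3-O-allyl-5,7,3',4',5'-penta-O-benzyl-epigallocatechin-4-ol (2,3-cis; C4 epimers) | C=CCO[C@@H]1C(O)c7c(OCc9ccccc9)cc(OCc9ccccc9)cc7O[C@@H]1c5cc(OCc9ccccc9)c(OCc9ccccc9)c(OCc9ccccc9)c5
F5 | step 11 | (2R,3S)-3-(allyloxy)-5,7-bis(benzyloxy)-2-[3,4,5-tris(benzyloxy)phenyl]chroman-4-one (2,3-cis) | C=CCO[C@@H]1C(=O)c7c(OCc9ccccc9)cc(OCc9ccccc9)cc7O[C@@H]1c5cc(OCc9ccccc9)c(OCc9ccccc9)c(OCc9ccccc9)c5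
F6 | step 14 | 4β-(2-ethoxyethoxy)-5,7,3',4',5'-penta-O-benzyl-(−)-epigallocatechin (3,4-trans) | O[C@@H]1[C@@H](OCCOCC)c7c(OCc9ccccc9)cc(OCc9ccccc9)cc7O[C@@H]1c5cc(OCc9ccccc9)c(OCc9ccccc9)c(OCc9ccccc9)c5
F7 | step 14 | 3-O-acetyl-4β-(2-ethoxyethoxy)-5,7,3',4',5'-penta-O-benzyl-(−)-epigallocatechin | CC(=O)O[C@@H]1[C@@H](OCCOCC)c7c(OCc9ccccc9)cc(OCc9ccccc9)cc7O[C@@H]1c5cc(OCc9ccccc9)c(OCc9ccccc9)c(OCc9ccccc9)c5
F8 | step 14 | 3-O-acetate of 27, (2R,3R,4R)-5,7-bis(benzyloxy)-4-(penta-O-benzylcatechin-8-yl)-2-[3,4,5-tris(benzyloxy)phenyl]chroman-3-yl acetate | CC(=O)O[C@@H]1[C@@H](c2c(OCc9ccccc9)cc(OCc9ccccc9)c3c2O[C@H](c4ccc(OCc9ccccc9)c(OCc9ccccc9)c4)[C@@H](OCc9ccccc9)C3)c7c(OCc9ccccc9)cc(OCc9ccccc9)cc7O[C@@H]1c5cc(OCc9ccccc9)c(OCc9ccccc9)c(OCc9ccccc9)c5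
F9 | step 8 | (2S,3R)-2-(allyloxy)-3-(triethylsilyloxy)-3-[3,4,5-tris(benzyloxy)phenyl]propanal | CC[Si](CC)(CC)O[C@H](c5cc(OCc9ccccc9)c(OCc9ccccc9)c(OCc9ccccc9)c5)[C@H](OCC=C)C=O
F10 | step 8 | (2R,3R)-2-(allyloxy)-1-(penta-O-benzylcatechin-8-yl)-3-(triethylsilyloxy)-3-[3,4,5-tris(benzyloxy)phenyl]propan-1-ol (C1 epimers) | CC[Si](CC)(CC)O[C@H](c5cc(OCc9ccccc9)c(OCc9ccccc9)c(OCc9ccccc9)c5)[C@H](OCC=C)C(O)c2c(OCc9ccccc9)cc(OCc9ccccc9)c3c2O[C@H](c4ccc(OCc9ccccc9)c(OCc9ccccc9)c4)[C@@H](OCc9ccccc9)C3
F11 | step 9 | 3,5-bis(benzyloxy)phenyl N-isopropylcarbamate | CC(C)NC(=O)Oc1cc(OCc2ccccc2)cc(OCc2ccccc2)c1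
F12 | step 9 | 3,5-bis(benzyloxy)-2-(trimethylsilyl)phenyl N-isopropylcarbamate | CC(C)NC(=O)Oc1cc(OCc2ccccc2)cc(OCc2ccccc2)c1[Si](C)(C)C
F0 | step 12 | none | none
A1 | alternative 1 | trideca-O-benzyl ether of 30 in which the lower O3 carries a benzyl carbonate in place of a benzyl ether | O=C(c6cc(OCc9ccccc9)c(OCc9ccccc9)c(OCc9ccccc9)c6)O[C@@H]1[C@@H](c2c(OCc9ccccc9)cc(OCc9ccccc9)c3c2O[C@H](c4ccc(OCc9ccccc9)c(OCc9ccccc9)c4)[C@@H](OC(=O)OCc9ccccc9)C3)c7c(OCc9ccccc9)cc(OCc9ccccc9)cc7O[C@@H]1c5cc(OCc9ccccc9)c(OCc9ccccc9)c(OCc9ccccc9)c5
A2 | alternative 1 | ring-D o-quinone methide on C4 of the perbenzylated epigallocatechin gallate unit (3,5-bis(benzyloxy)-6-methylidenecyclohexa-2,4-dien-1-one bonded through C2) | O=C(c6cc(OCc9ccccc9)c(OCc9ccccc9)c(OCc9ccccc9)c6)O[C@@H]1[C@@H](C2=C(OCc9ccccc9)C=C(OCc9ccccc9)C(=C)C2=O)c7c(OCc9ccccc9)cc(OCc9ccccc9)cc7O[C@@H]1c5cc(OCc9ccccc9)c(OCc9ccccc9)c(OCc9ccccc9)c5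
A3 | alternative 1 | benzyl (E)-2-[3,4-bis(benzyloxy)phenyl]ethenyl carbonate | O=C(OCc1ccccc1)O/C=C/c1ccc(OCc2ccccc2)c(OCc2ccccc2)c1
A4 | alternative 2 | 4-(penta-O-benzylcatechin-8-yl)-5,7-bis(benzyloxy)chroman-2-ol (C4 set; lactol anomers) | OC1C[C@@H](c2c(OCc9ccccc9)cc(OCc9ccccc9)c3c2O[C@H](c4ccc(OCc9ccccc9)c(OCc9ccccc9)c4)[C@@H](OCc9ccccc9)C3)c7c(OCc9ccccc9)cc(OCc9ccccc9)cc7O1
A5 | alternative 2 | (E)-3-(penta-O-benzylcatechin-8-yl)prop-2-enal | O=C/C=C/c2c(OCc9ccccc9)cc(OCc9ccccc9)c3c2O[C@H](c4ccc(OCc9ccccc9)c(OCc9ccccc9)c4)[C@@H](OCc9ccccc9)C3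
A6 | alternative 3 | 2-hydroxy-3-(tert-butyldimethylsilyloxy)-5,7-bis(benzyloxy)-4-(penta-O-benzylcatechin-8-yl)-2-[3,4,5-tris(benzyloxy)phenyl]chromane (C3 and C4 set; C2 anomers) | CC(C)(C)[Si](C)(C)O[C@@H]1[C@@H](c2c(OCc9ccccc9)cc(OCc9ccccc9)c3c2O[C@H](c4ccc(OCc9ccccc9)c(OCc9ccccc9)c4)[C@@H](OCc9ccccc9)C3)c7c(OCc9ccccc9)cc(OCc9ccccc9)cc7OC1(O)c5cc(OCc9ccccc9)c(OCc9ccccc9)c(OCc9ccccc9)c5
A7 | alternative 3 | [2-hydroxy-4,6-bis(benzyloxy)phenyl](penta-O-benzylcatechin-8-yl)methanol (carbinol epimers) | OC(c7c(OCc9ccccc9)cc(OCc9ccccc9)cc7O)c2c(OCc9ccccc9)cc(OCc9ccccc9)c3c2O[C@H](c4ccc(OCc9ccccc9)c(OCc9ccccc9)c4)[C@@H](OCc9ccccc9)C3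
A8 | alternative 3 | 2-(tert-butyldimethylsilyloxy)-1-[3,4,5-tris(benzyloxy)phenyl]ethan-1-one | CC(C)(C)[Si](C)(C)OCC(=O)c5cc(OCc9ccccc9)c(OCc9ccccc9)c(OCc9ccccc9)c5
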